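## Retrosynthetic overview

1. The target comes from atripliciolide 21 by a last-step esterification with tigloyl chloride.
2. The furanone (O10–C3 bond) is closed last, by transannular 5-endo-dig addition in the ten-membered α′-hydroxy ynone 20, which is generated by oxidising C1 of the germacranolide-type triol 19 (oxidise, then cyclise, as in the presumed biosynthesis).
3. The ten-membered carbocycle and the 6,12-lactone form together in one Cr(II) allylation/lactonisation of the acyclic enal/2-(bromomethyl)enoate 17; the bond made is C6–C7, the one nature makes when farnesyl diphosphate closes to the germacrane ring.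
4. 17 comes from the Baylis–Hillman adduct 11 (C11–C13 from methyl acrylate) by acetylide opening of its γ-lactone with enynol 12 (C1–C2), oxidation and SN2′ bromination.
5. 11 comes from lactone 8, built by a Cu-box Mukaiyama aldol (C10) and a Ru transfer hydrogenation (C8). Ring order: sacrificial γ-lactone, then carbocycle plus α-methylene lactone, then furanone.

Atom labels such as C6 or O10 use germacrane numbering of the target: ring C1–C10, lactone carbonyl C12, exo-methylene C13, methyl C14 on C10, methyl C15 on C4.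

Assumption: the sense of induction of the two chiral catalysts (steps 2 and 3) is taken by analogy from published models for related substrates; if either is opposite, the enantiomeric ligand is used.

## Route

Step 1
Reactants: 1 1,1-dimethoxypropan-2-one
Product: 3 [(3,3-dimethoxyprop-1-en-2-yl)oxy]trimethylsilane, via lithium enolate 2 (not isolated)
Conditions: LDA, THF, −78 °C; TMSCl, −78 °C → rt
Reagents that add atoms: chlorotrimethylsilane, C[Si](C)(C)Cl
Why: Kinetic deprotonation takes the unhindered methyl group rather than the acetal C–H, and O-silylation of the enolate gives the silyl enol ether; no stereocentre is formed.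

Step 2
Reactants: 3 [(3,3-dimethoxyprop-1-en-2-yl)oxy]trimethylsilane; 4 methyl pyruvate
Product: 6 methyl (2R)-2-hydroxy-5,5-dimethoxy-2-methyl-4-oxopentanoate, via silyl ether 5 (not isolated)
Conditions: [Cu((R,R)-t-Bu-box)](OTf)2 (10 mol%), THF, −78 °C; then 1 M HCl
Reagents that add atoms: none
Why: Evans Cu(II)–bis(oxazoline) Mukaiyama aldol, in which the pyruvate is chelated on copper and the enolsilane attacks the face left open by the tert-butyl groups, setting C10 (2R); the acidic work-up removes the transferred silyl group.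

Step 3
Reactants: 6 methyl (2R)-2-hydroxy-5,5-dimethoxy-2-methyl-4-oxopentanoate
Product: 8 (3R,5R)-5-(dimethoxymethyl)-3-hydroxy-3-methyloxolan-2-one, via diol ester 7 (not isolated)
Conditions: RuCl(p-cymene)[(R,R)-TsDPEN] (1 mol%), HCO2H/Et3N (5:2), 30 °C; then Et3N, toluene, 60 °C
Reagents that add atoms: none
Why: Noyori asymmetric transfer hydrogenation sets C8 (4R) under catalyst control, and the γ-hydroxy ester then closes to the γ-lactone by base-mediated transesterification, which ties up O8 and C1 until step 6.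

Step 4
Reactants: 8 (3R,5R)-5-(dimethoxymethyl)-3-hydroxy-3-methyloxolan-2-one
Product: 9 (2R,4R)-4-hydroxy-4-methyl-5-oxooxolane-2-carbaldehyde
Conditions: TFA/H2O (9:1), 0 °C → rt
Reagents that add atoms: water, O
Why: Acid hydrolysis of the electron-poor α-acyloxy dimethyl acetal, tolerated by the lactone and the tertiary alcohol; C8 is not enolised under acid, and the product exists partly as hydrate or bicyclic lactol.

Step 5
Reactants: 9 (2R,4R)-4-hydroxy-4-methyl-5-oxooxolane-2-carbaldehyde; 10 methyl acrylate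
Product: 11 methyl 2-{hydroxy[(2R,4R)-4-hydroxy-4-methyl-5-oxooxolan-2-yl]methyl}prop-2-enoate
Conditions: DABCO (0.5 equiv), neat 10 (10 equiv), rt
Reagents that add atoms: none
Why: Morita–Baylis–Hillman reaction of the activated α-acyloxy aldehyde; the new carbinol centre (C7) forms as an epimer mixture that is erased in step 8.

Step 6
Reactants: 11 methyl 2-{hydroxy[(2R,4R)-4-hydroxy-4-methyl-5-oxooxolan-2-yl]methyl}prop-2-enoate; 12 (2Z)-3-methylpent-2-en-4-yn-1-ol
Product: 15 methyl 2-[(2R,4R,8Z)-1,2,4,5,10-pentahydroxy-4,8-dimethyldec-8-en-6-yn-1-yl]prop-2-enoate, via dilithio enynolate 13 (not isolated), via ynone tetraol 14 (not isolated)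
Conditions: 12 (5 equiv), n-BuLi (10 equiv), THF, −78 → 0 °C; 11, −78 °C; then CeCl3·7H2O, NaBH4, MeOH, −78 → −40 °C; 1 M HCl to pH 6
Reagents that add atoms: none
Why: Lithium acetylide addition to the lactone (far more electrophilic than the conjugated methyl ester) stops at the tetrahedral hemiketalate, and the ynone released on adding methanol is reduced at once under Luche conditions, so C1 is carried as a carbinol (epimers) that the allylchromium of step 9 cannot attack; no existing stereocentre is touched.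

Step 7
Reactants: 15 methyl 2-[(2R,4R,8Z)-1,2,4,5,10-pentahydroxy-4,8-dimethyldec-8-en-6-yn-1-yl]prop-2-enoate
Product: 16 methyl 2-[(2R,4R,8Z)-1,2,4,5-tetrahydroxy-4,8-dimethyl-10-oxodec-8-en-6-yn-1-yl]prop-2-enoate
Conditions: Cu(MeCN)4OTf, 2,2′-bipyridine, TEMPO (5 mol% each), N-methylimidazole (10 mol%), air, MeCN, rt
Reagents that add atoms: none
Why: Stahl Cu/TEMPO aerobic oxidation takes only the primary allylic alcohol to the (Z)-enal and leaves the secondary and tertiary hydroxyls and the olefin geometry unchanged.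

Step 8
Reactants: 16 methyl 2-[(2R,4R,8Z)-1,2,4,5-tetrahydroxy-4,8-dimethyl-10-oxodec-8-en-6-yn-1-yl]prop-2-enoate
Product: 17 methyl (2Z,4R,6R,10Z)-2-(bromomethyl)-4,6,7-trihydroxy-6,10-dimethyl-12-oxododeca-2,10-dien-8-ynoate
Conditions: NBS (1.2 equiv), Me2S (1.4 equiv), CH2Cl2, −30 → 0 °C; used at once
Reagents that add atoms: N-bromosuccinimide, O=C1CCC(=O)N1Br
Why: Corey–Kim-type activation of the Baylis–Hillman alcohol as an alkoxysulfonium salt and SN2′ attack of bromide give the conjugated (Z)-2-(bromomethyl)enoate, while the other hydroxyls return unchanged on work-up.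

Step 9
Reactants: 17 methyl (2Z,4R,6R,10Z)-2-(bromomethyl)-4,6,7-trihydroxy-6,10-dimethyl-12-oxododeca-2,10-dien-8-ynoate
Product: 19 (4Z,6R,7R,8R,10R)-1,8,10-trihydroxygermacra-4,11(13)-dien-2-yn-12,6-olide, via hydroxy ester 18 (not isolated)
Conditions: CrCl2 (10 equiv), THF, 2 mM (17 added over 12 h), rt; aq. NH4Cl
Reagents that add atoms: none
Why: Intramolecular Nozaki–Hiyama (Cr(II) Barbier) allylation in which the 2-(methoxycarbonyl)allylchromium adds through C7 to the enal and closes C6–C7; allylic strain keeps H8 in the allyl plane so the aldehyde adds anti to the C9 branch (fixing C7 from C8), the ring-constrained chair-like transition state places C5 and C8 anti across the new bond (6R,7R), and the C6 chromium alkoxide then attacks the ester to give the trans-fused 6,12-olide (precedent: Cr(II) cyclisations of ω-formyl 2-(bromomethyl)enoates to trans-germacranolides).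

Step 10
Reactants: 19 (4Z,6R,7R,8R,10R)-1,8,10-trihydroxygermacra-4,11(13)-dien-2-yn-12,6-olide
Product: 21 atripliciolide, via macrocyclic ynone 20 (not isolated)
Conditions: MnO2 (20 equiv), CH2Cl2, rt; filter; (Ph3P)AuNTf2 (5 mol%), CH2Cl2, rt
Reagents that add atoms: none
Why: Proposed new method: MnO2 oxidises only the propargylic C1 carbinol (both epimers converge) to a strained cyclodecenynone in which the C10 hydroxyl sits over C3, and π-acid activation then closes the 3(2H)-furanone by transannular 5-endo-dig oxa-Michael addition with C10 unchanged; the closest known reaction is the gold-, mercury- or base-mediated cyclisation of acyclic α′-hydroxy ynones to 3(2H)-furanones.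

Step 11
Reactants: 21 atripliciolide; 22 tigloyl chloride
Product: 23 atripliciolide tiglate
Conditions: 22 (1.5 equiv), Et3N, DMAP (cat.), CH2Cl2, 0 °C → rt
Reagents that add atoms: none
Why: DMAP-catalysed acylation of the only remaining hydroxyl (C8, secondary) with the acid chloride; no stereocentre is touched and the E-geometry of the tiglate is kept.

## Compound list

1 | 1,1-dimethoxypropan-2-one | CC(=O)C(OC)OC | starting material
2 | lithium 3,3-dimethoxyprop-1-en-2-olate | [Li]OC(=C)C(OC)OC | intermediate (not isolated)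
3 | [(3,3-dimethoxyprop-1-en-2-yl)oxy]trimethylsilane | C=C(O[Si](C)(C)C)C(OC)OC | intermediate
4 | methyl pyruvate | CC(=O)C(=O)OC | starting material
5 | methyl (2R)-5,5-dimethoxy-2-methyl-4-oxo-2-[(trimethylsilyl)oxy]pentanoate | COC(OC)C(=O)C[C@@](C)(O[Si](C)(C)C)C(=O)OC | intermediate (not isolated)
6 | methyl (2R)-2-hydroxy-5,5-dimethoxy-2-methyl-4-oxopentanoate | COC(OC)C(=O)C[C@@](C)(O)C(=O)OC | intermediate
7 | methyl (2R,4R)-2,4-dihydroxy-5,5-dimethoxy-2-methylpentanoate | COC(OC)[C@H](O)C[C@@](C)(O)C(=O)OC | intermediate (not isolated)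
8 | (3R,5R)-5-(dimethoxymethyl)-3-hydroxy-3-methyloxolan-2-one (OH cis to the acetal branch) | COC(OC)[C@H]1C[C@@](C)(O)C(=O)O1 | intermediate
9 | (2R,4R)-4-hydroxy-4-methyl-5-oxooxolane-2-carbaldehyde | O=C[C@H]1C[C@@](C)(O)C(=O)O1 | intermediate
10 | methyl acrylate | C=CC(=O)OC | starting material
11 | methyl 2-{hydroxy[(2R,4R)-4-hydroxy-4-methyl-5-oxooxolan-2-yl]methyl}prop-2-enoate (carbinol epimers) | C=C(C(=O)OC)C(O)[C@H]1C[C@@](C)(O)C(=O)O1 | intermediate
12 | (2Z)-3-methylpent-2-en-4-yn-1-ol | C#C/C(C)=C\CO | starting material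
13 | dilithium salt of 12 (lithium acetylide and alkoxide) | [Li]C#C/C(C)=C\CO[Li] | intermediate (not isolated)
14 | methyl 2-[(2R,4R,8Z)-1,2,4,10-tetrahydroxy-4,8-dimethyl-5-oxodec-8-en-6-yn-1-yl]prop-2-enoate | OC/C=C(/C)C#CC(=O)[C@](C)(O)C[C@@H](O)C(O)C(=C)C(=O)OC | intermediate (not isolated)
15 | methyl 2-[(2R,4R,8Z)-1,2,4,5,10-pentahydroxy-4,8-dimethyldec-8-en-6-yn-1-yl]prop-2-enoate (epimers at side-chain C1 and C5) | OC/C=C(/C)C#CC(O)[C@](C)(O)C[C@@H](O)C(O)C(=C)C(=O)OC | intermediate
16 | methyl 2-[(2R,4R,8Z)-1,2,4,5-tetrahydroxy-4,8-dimethyl-10-oxodec-8-en-6-yn-1-yl]prop-2-enoate | O=C/C=C(/C)C#CC(O)[C@](C)(O)C[C@@H](O)C(O)C(=C)C(=O)OC | intermediate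
17 | methyl (2Z,4R,6R,10Z)-2-(bromomethyl)-4,6,7-trihydroxy-6,10-dimethyl-12-oxododeca-2,10-dien-8-ynoate (C7 epimers) | O=C/C=C(/C)C#CC(O)[C@](C)(O)C[C@@H](O)/C=C(\CBr)C(=O)OC | intermediate
18 | methyl (4Z,6R,7R,8R,10R)-1,6,8,10-tetrahydroxygermacra-4,11(13)-dien-2-yn-12-oate (C1 epimers) | C=C(C(=O)OC)[C@H]1[C@H](O)/C=C(/C)C#CC(O)[C@](C)(O)C[C@H]1O | intermediate (not isolated)
19 | (4Z,6R,7R,8R,10R)-1,8,10-trihydroxygermacra-4,11(13)-dien-2-yn-12,6-olide (C1 epimers) | C=C1C(=O)O[C@@H]2/C=C(/C)C#CC(O)[C@](C)(O)C[C@@H](O)[C@@H]12 | intermediate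
20 | (4Z,6R,7R,8R,10R)-8,10-dihydroxy-1-oxogermacra-4,11(13)-dien-2-yn-12,6-olide | C=C1C(=O)O[C@@H]2/C=C(/C)C#CC(=O)[C@](C)(O)C[C@@H](O)[C@@H]12 | intermediate (not isolated)
21 | atripliciolide, (4Z,6R,7R,8R,10R)-8-hydroxy-1-oxo-3,10-epoxygermacra-2,4,11(13)-trien-12,6-olide | C=C1C(=O)O[C@@H]2/C=C(/C)C3=CC(=O)[C@@](C)(C[C@@H](O)[C@@H]12)O3 | intermediate
22 | tigloyl chloride, (2E)-2-methylbut-2-enoyl chloride | O=C(Cl)/C(C)=C/C | starting material
23 | atripliciolide tiglate, the 8-O-[(2E)-2-methylbut-2-enoyl] ester of 21 | C=C1C(=O)O[C@@H]2/C=C(/C)C3=CC(=O)[C@@](C)(C[C@@H](OC(=O)/C(C)=C/C)[C@@H]12)O3 | target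

## Step count and risks

Total step count: 11. Longest linear sequence: 11 (1 → 23); compounds 4, 10, 12 and 22 are bought.

Step 9 (Cr(II) ring closure) is the most likely to fail, through oligomerisation, a wrong C6/C7 relationship or loss of the hydroxy bromide 17. The fallback inverts the order of the two late ring closures and sets out from 14, obtained by stopping step 6 before the borohydride stage. Gold(I)-catalysed 5-endo-dig cyclisation of this acyclic α′-hydroxy ynone gives the furanone methyl 2-{(2R)-1,2-dihydroxy-3-[(2R)-5-[(2Z)-4-hydroxybut-2-en-2-yl]-2-methyl-3-oxo-2,3-dihydrofuran-2-yl]propyl}prop-2-enoate F1. Cu/TEMPO/air oxidation gives the enal methyl 2-{(2R)-1,2-dihydroxy-3-[(2R)-2-methyl-3-oxo-5-[(2Z)-4-oxobut-2-en-2-yl]-2,3-dihydrofuran-2-yl]propyl}prop-2-enoate F2, and NBS/Me2S gives the allylic bromide methyl (2Z,4R)-2-(bromomethyl)-4-hydroxy-5-[(2R)-2-methyl-3-oxo-5-[(2Z)-4-oxobut-2-en-2-yl]-2,3-dihydrofuran-2-yl]pent-2-enoate F3. CrCl2 under high dilution then closes C6–C7 on a substrate whose C1 carbonyl is an inert vinylogous ester, through methyl (4Z,6R,7R,8R,10R)-6,8-dihydroxy-1-oxo-3,10-epoxygermacra-2,4,11(13)-trien-12-oate F4 (not isolated), which lactonises to 21. The route is rejoined at 21, before step 11.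

Step 6 (acetylide opening of the lactone beside the acrylate ester) may fail through attack on the methyl ester or relactonisation of the freed C8 hydroxyl. The fallback sets out from 11. Its lactone is opened with Me2AlN(OMe)Me (from AlMe3 and MeNHOMe·HCl) to the Weinreb amide methyl 2-{(2R,4R)-1,2,4-trihydroxy-5-[methoxy(methyl)amino]-4-methyl-5-oxopentyl}prop-2-enoate F5. The bis(bromomagnesium) derivative of 12 F6 (from 12 and EtMgBr) acylates only the Weinreb amide and gives 14, which is reduced with NaBH4/CeCl3 as in step 6. The route is rejoined at 15.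

Step 5 (Baylis–Hillman reaction on the lactol-masked, base-sensitive aldehyde) may fail through slow reaction or epimerisation at C8 under DABCO. The fallback sets out from 9 and installs the acrylate unit without an amine base by vinylalumination. Methyl propiolate is hydroaluminated with DIBAL-H/NMO to methyl 2-[bis(2-methylpropyl)alumanyl]prop-2-enoate F7, which adds to the aldehyde of 9 under Lewis-acidic conditions and gives 11 after aqueous work-up. The route is rejoined at 11.

Further compounds
F1 | step 9 | methyl 2-{(2R)-1,2-dihydroxy-3-[(2R)-5-[(2Z)-4-hydroxybut-2-en-2-yl]-2-methyl-3-oxo-2,3-dihydrofuran-2-yl]propyl}prop-2-enoate | OC/C=C(/C)C1=CC(=O)[C@@](C)(C[C@@H](O)C(O)C(=C)C(=O)OC)O1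
F2 | step 9 | methyl 2-{(2R)-1,2-dihydroxy-3-[(2R)-2-methyl-3-oxo-5-[(2Z)-4-oxobut-2-en-2-yl]-2,3-dihydrofuran-2-yl]propyl}prop-2-enoate | O=C/C=C(/C)C1=CC(=O)[C@@](C)(C[C@@H](O)C(O)C(=C)C(=O)OC)O1
F3 | step 9 | methyl (2Z,4R)-2-(bromomethyl)-4-hydroxy-5-[(2R)-2-methyl-3-oxo-5-[(2Z)-4-oxobut-2-en-2-yl]-2,3-dihydrofuran-2-yl]pent-2-enoate | O=C/C=C(/C)C1=CC(=O)[C@@](C)(C[C@@H](O)/C=C(\CBr)C(=O)OC)O1
F4 | step 9 | methyl (4Z,6R,7R,8R,10R)-6,8-dihydroxy-1-oxo-3,10-epoxygermacra-2,4,11(13)-trien-12-oate | C=C(C(=O)OC)[C@H]1[C@H](O)/C=C(/C)C2=CC(=O)[C@@](C)(C[C@H]1O)O2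
F5 | step 6 | methyl 2-{(2R,4R)-1,2,4-trihydroxy-5-[methoxy(methyl)amino]-4-methyl-5-oxopentyl}prop-2-enoate | CON(C)C(=O)[C@](C)(O)C[C@@H](O)C(O)C(=C)C(=O)OC
F6 | step 6 | bis(bromomagnesium) derivative of (2Z)-3-methylpent-2-en-4-yn-1-ol | Br[Mg]C#C/C(C)=C\CO[Mg]Br
F7 | step 5 | methyl 2-[bis(2-methylpropyl)alumanyl]prop-2-enoate | C=C(C(=O)OC)[Al](CC(C)C)CC(C)C
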